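**Retrosynthetic overview**

1. Target 19 ⇐ chromene-free dimer 17 + 3-methylbut-2-enal 18. The pyran ring is closed last: C–C bond at the one free CH of ring B, C–O bond at the hydroxyl beside the isobutyryl ketone.
2. Ring B is an isobutyrylphloroglucinol whose bridge-bearing carbon lies between two C–OH carbons. Its six carbons are therefore C-1 to C-6 of methyl 8-methyl-3,5,7-trioxononanoate carrying the ring A methylene on C-2 (16). Claisen folding makes the bond between the acyl-bearing carbon (C-6) and the adjacent C–OH carbon (ester C-1).
3. A C–H acidic malonate cannot acylate a diketone dianion, so 16 is released in the flask from its lactone, the 4-hydroxy-2-pyrone 15. 15 ⇐ ring A monomer 10 + pyrone 13 + one carbon (Mannich/Michael bridge); 13 ⇐ triacetic acid lactone 11 + methyl isobutyrate 12.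
4. Ring A monomer 10 ⇐ the same Claisen folding of the 2,2-disubstituted triketo ester 9 ⇐ acid 6 + dianion of 5-methylhexane-2,4-dione 7. The quaternary stereocenter ⇐ asymmetric phase-transfer prenylation of the mixed methylmalonate 3.
5. Order of ring formation: ring A (step 6), ring B (step 9), pyran ring (step 10). The pyrone ring of 11 is bought and opened in step 9.

Key step: step 9

Assumption on step 3: the sense of induction is assigned by analogy with benzylic and simple allylic bromides on this malonate class, for which the (S,S) catalyst is taken to give the (S) ester; the (R,R) catalyst is therefore specified, the configuration of 5 has to be confirmed by correlation, and the antipodal catalyst would be used with no other change if the sense were opposite.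

Remark: compounds are drawn and named as the tautomers of the target SMILES; the spatial arrangement at the quaternary carbon is the same from 5 to 19, and the change from (R) in 5 to (S) afterwards comes only from the CIP priorities.

**Route**

Step 1
Reactants: 1 2,2,5-trimethyl-1,3-dioxane-4,6-dione
Product: 2 3-(tert-butoxy)-2-methyl-3-oxopropanoic acid (racemic)
Conditions: t-BuOH, reflux
Reagents that add atoms: tert-butanol, CC(C)(C)O
Why: Alcoholysis of a Meldrum's acid: tert-butanol opens the activated cyclic diester, acetone is lost, and the malonic half ester should form without decarboxylation at this temperature.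

Step 2
Reactants: 2 3-(tert-butoxy)-2-methyl-3-oxopropanoic acid
Product: 3 tert-butyl 2,2-diphenylethyl 2-methylpropanedioate
Conditions: 2,2-diphenylethanol, DCC, DMAP (cat.), CH2Cl2, 0 °C to rt
Reagents that add atoms: 2,2-diphenylethanol, OCC(c1ccccc1)c1ccccc1
Why: Steglich esterification (carbodiimide activation, DMAP acyl transfer) of the half ester with a primary alcohol gives the mixed malonate that the asymmetric alkylation needs.

Step 3
Reactants: 3 tert-butyl 2,2-diphenylethyl 2-methylpropanedioate; 4 1-bromo-3-methylbut-2-ene
Product: 5 1-tert-butyl 3-(2,2-diphenylethyl) (R)-2-methyl-2-(3-methylbut-2-en-1-yl)propanedioate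
Conditions: (R,R)-3,4,5-trifluorophenyl-NAS bromide (5 mol %), 50% aq KOH, toluene, −40 °C
Reagents that add atoms: none
Why: Catalytic asymmetric phase-transfer alkylation of an α-methylmalonate: the Maruoka-type N-spiro binaphthyl ammonium cation pairs with the enolate, tells the tert-butyl ester from the 2,2-diphenylethyl ester and leaves one face open to SN2 attack on the primary allylic bromide, so the quaternary stereocenter is set by catalyst control.

Step 4
Reactants: 5 1-tert-butyl 3-(2,2-diphenylethyl) (R)-2-methyl-2-(3-methylbut-2-en-1-yl)propanedioate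
Product: 6 (S)-2-[(2,2-diphenylethoxy)carbonyl]-2,5-dimethylhex-4-enoic acid
Conditions: Me3SiOTf, 2,6-lutidine, CH2Cl2, 0 °C to rt; then H2O (pH 4)
Reagents that add atoms: none
Why: Silyl triflate cleavage of a tert-butyl ester (O-silylation, loss of the tert-butyl cation as 2-methylpropene, hydrolysis of the silyl ester on work-up) under lutidine-buffered conditions that spare the primary ester and the trisubstituted alkene, which a protic acid could lactonize; the quaternary center cannot epimerize.

Step 5
Reactants: 6 (S)-2-[(2,2-diphenylethoxy)carbonyl]-2,5-dimethylhex-4-enoic acid; 7 5-methylhexane-2,4-dione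
Product: 9 2,2-diphenylethyl (S)-2,8-dimethyl-2-(3-methylbut-2-en-1-yl)-3,5,7-trioxononanoate, via acyl imidazolide 8 (not isolated)
Conditions: 6, CDI, THF, rt; then added to the dianion of 7 [7 (3.5 equiv), LiN(i-Pr)2 (7 equiv), THF, 0 °C] at −78 to 0 °C; then aq HCl
Reagents that add atoms: none
Why: Claisen-type C-acylation of a 1,3-diketone dianion, which reacts at its terminal carbanion (the methyl carbon, deprotonated in preference to the isopropyl methine), with an acyl imidazolide that has no α-hydrogen and is far more electrophilic than the hindered ester; the excess dianion absorbs the acidity of imidazole and of the triketone formed.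

Step 6
Reactants: 9 2,2-diphenylethyl (S)-2,8-dimethyl-2-(3-methylbut-2-en-1-yl)-3,5,7-trioxononanoate
Product: 10 (S)-3,5-dihydroxy-4-methyl-4-(3-methylbut-2-en-1-yl)-2-(2-methylpropanoyl)cyclohexa-2,5-dien-1-one (ring A monomer)
Conditions: KOt-Bu (3 equiv), THF, 0 °C to rt; then 1 M HCl
Reagents that add atoms: none
Why: Intramolecular Claisen (Dieckmann-type) condensation: the carbanion at C-6, between the C-5 and C-7 ketones, attacks the primary ester in a 6-exo-trig closure, aldol folding is impossible because C-2 is quaternary, and the 2-acylcyclohexane-1,3,5-trione leaves all equilibria as its stabilized anion; the quaternary stereocenter is not touched.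

Step 7
Reactants: 11 4-hydroxy-6-methyl-2H-pyran-2-one; 12 methyl 2-methylpropanoate
Product: 13 4-hydroxy-6-(3-methyl-2-oxobutyl)-2H-pyran-2-one
Conditions: LiN(i-Pr)2 (3.2 equiv), THF, −78 °C; then 12, −78 to 0 °C; then aq HCl
Reagents that add atoms: none
Why: Vinylogous Claisen condensation: the dianion of the pyrone (4-oxygen and the 6-methyl carbon) is acylated by the ester at the exocyclic carbanion, its most nucleophilic site, and the third equivalent of base takes up the more acidic product.

Step 8
Reactants: 10 ring A monomer; 13 4-hydroxy-6-(3-methyl-2-oxobutyl)-2H-pyran-2-one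
Product: 15 (S)-3,5-dihydroxy-6-{[4-hydroxy-6-(3-methyl-2-oxobutyl)-2-oxo-2H-pyran-3-yl]methyl}-4-methyl-4-(3-methylbut-2-en-1-yl)-2-(2-methylpropanoyl)cyclohexa-2,5-dien-1-one, via ring A Mannich base 14 (not isolated)
Conditions: [Me2N=CH2]I (1.05 equiv), MeCN, 0 °C to rt; then 13 (2 equiv), 60 °C
Reagents that add atoms: N,N-dimethylmethyleneiminium iodide, C=[N+](C)C.[I-]
Why: Mannich aminomethylation at the only unsubstituted nucleophilic carbon of ring A (C-6), then thermal loss of dimethylamine to the 6-methylene trione and Michael addition of the 4-hydroxy-2-pyrone through C-3, its usual nucleophilic site, is the established way to unsymmetrical methylene-bridged dimers, and converting 10 fully into 14 before the pyrone is added in excess keeps free ring A away from its own methide.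

Step 9
Reactants: 15 pyrone-bridged ring A compound
Product: 17 (S)-3,5-dihydroxy-4-methyl-4-(3-methylbut-2-en-1-yl)-2-(2-methylpropanoyl)-6-{[2,4,6-trihydroxy-3-(2-methylpropanoyl)phenyl]methyl}cyclohexa-2,5-dien-1-one, via bridged triketo ester 16 (not isolated)
Conditions: Mg(OMe)2 (10 equiv), MeOH, reflux; then 1 M HCl
Reagents that add atoms: none
Why: Mg(OMe)2 turns 15 into its magnesium polyenolate, methoxide adds to the lactone carbonyl C-2 of the pyrone and the ring opens to the chelated polyanion of 16 (either epimer at C-2, a carbon that becomes aromatic); the carbanion at chain C-6, between the isobutyryl ketone and the C-5 ketone, then attacks the ester carbonyl C-1, methoxide leaves and the cyclohexane-1,3,5-trione enolizes irreversibly to the triphenol. The closest known reactions are the magnesium methoxide Claisen cyclizations of 3,5,7-triketo esters and of their pyrone lactones, the 6-(2-oxoalkyl)-4-hydroxy-2-pyrones, to acylphloroglucinols, a biomimetic polyketide folding. Ring B closes by a 6-exo-trig attack of the enolate carbon on the ester, which forms the bond between the acyl-bearing carbon and the adjacent C–OH carbon. No stereocenter is formed, and the quaternary carbon of ring A has no pathway for epimerization. The step needs Claisen (C-6 to C-1) and not aldol (C-2 to C-7) folding: C-2 is tertiary and carries the bulky ring A methylene, the C-7 ketone is shielded by isopropyl, an aldol closure through the isopropyl methine cannot aromatize and reverts, and relactonization to the pyrone is reversible, so the aromatic Claisen product should be the sink under a chelating non-aqueous base. The step also needs the CH2 bridge to survive, which is expected because ring A sits as its magnesium triketonate, a poor leaving group for retro-Michael cleavage and inert to methoxide.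

Step 10
Reactants: 17 chromene-free dimer; 18 3-methylbut-2-enal
Product: 19 (S)-6-{[5,7-dihydroxy-2,2-dimethyl-8-(2-methylpropanoyl)-2H-chromen-6-yl]methyl}-3,5-dihydroxy-4-methyl-4-(3-methylbut-2-en-1-yl)-2-(2-methylpropanoyl)cyclohexa-2,5-dien-1-one (CNP0301804.1)
Conditions: ethylenediammonium diacetate (20 mol %), toluene, 80 °C
Reagents that add atoms: none
Why: Amine-salt-catalysed chromene annulation: Knoevenagel-type condensation of the enal at the one free aromatic CH of ring B gives an ortho-quinone methide, which closes by oxa-6π electrocyclization, expected on the hydroxyl beside the isobutyryl group because the hydroxyls flanking the bridge are held in hydrogen bonds to ring A oxygens; ring A has no free nucleophilic carbon and no stereocenter is formed.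

**Compound list**

1 | 2,2,5-trimethyl-1,3-dioxane-4,6-dione | CC1C(=O)OC(C)(C)OC1=O | starting material
2 | 3-(tert-butoxy)-2-methyl-3-oxopropanoic acid (racemic) | CC(C(=O)O)C(=O)OC(C)(C)C | intermediate
3 | tert-butyl 2,2-diphenylethyl 2-methylpropanedioate | CC(C(=O)OCC(c1ccccc1)c1ccccc1)C(=O)OC(C)(C)C | intermediate
4 | 1-bromo-3-methylbut-2-ene | CC(C)=CCBr | starting material
5 | 1-tert-butyl 3-(2,2-diphenylethyl) (R)-2-methyl-2-(3-methylbut-2-en-1-yl)propanedioate | CC(C)=CC[C@@](C(=O)OCC(c1ccccc1)c1ccccc1)(C)C(=O)OC(C)(C)C | intermediate
6 | (S)-2-[(2,2-diphenylethoxy)carbonyl]-2,5-dimethylhex-4-enoic acid | CC(C)=CC[C@@](C(=O)OCC(c1ccccc1)c1ccccc1)(C)C(=O)O | intermediate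
7 | 5-methylhexane-2,4-dione | CC(C)C(=O)CC(C)=O | starting material
8 | 2,2-diphenylethyl (S)-2-(1H-imidazole-1-carbonyl)-2,5-dimethylhex-4-enoate (acyl imidazolide) | CC(C)=CC[C@@](C(=O)OCC(c1ccccc1)c1ccccc1)(C)C(=O)n1ccnc1 | intermediate
9 | 2,2-diphenylethyl (S)-2,8-dimethyl-2-(3-methylbut-2-en-1-yl)-3,5,7-trioxononanoate | CC(C)=CC[C@@](C(=O)OCC(c1ccccc1)c1ccccc1)(C)C(=O)CC(=O)CC(=O)C(C)C | intermediate
10 | (S)-3,5-dihydroxy-4-methyl-4-(3-methylbut-2-en-1-yl)-2-(2-methylpropanoyl)cyclohexa-2,5-dien-1-one (ring A monomer) | CC(C)=CC[C@@]1(C)C(O)=CC(=O)C(C(=O)C(C)C)=C1O | intermediate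
11 | 4-hydroxy-6-methyl-2H-pyran-2-one | CC1=CC(O)=CC(=O)O1 | starting material
12 | methyl 2-methylpropanoate | COC(=O)C(C)C | starting material
13 | 4-hydroxy-6-(3-methyl-2-oxobutyl)-2H-pyran-2-one | CC(C)C(=O)CC1=CC(O)=CC(=O)O1 | intermediate
14 | (S)-6-[(dimethylamino)methyl]-3,5-dihydroxy-4-methyl-4-(3-methylbut-2-en-1-yl)-2-(2-methylpropanoyl)cyclohexa-2,5-dien-1-one (ring A Mannich base) | CC(C)=CC[C@@]1(C)C(O)=C(CN(C)C)C(=O)C(C(=O)C(C)C)=C1O | intermediate
15 | (S)-3,5-dihydroxy-6-{[4-hydroxy-6-(3-methyl-2-oxobutyl)-2-oxo-2H-pyran-3-yl]methyl}-4-methyl-4-(3-methylbut-2-en-1-yl)-2-(2-methylpropanoyl)cyclohexa-2,5-dien-1-one | CC(C)=CC[C@@]1(C)C(O)=C(CC2=C(O)C=C(CC(=O)C(C)C)OC2=O)C(=O)C(C(=O)C(C)C)=C1O | intermediate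
16 | methyl 8-methyl-3,5,7-trioxononanoate carrying on C-2 the methylene of ring A (ring A as in 10, attached through C-6; either epimer at C-2) | CC(C)=CC[C@@]1(C)C(O)=C(CC(C(=O)OC)C(=O)CC(=O)CC(=O)C(C)C)C(=O)C(C(=O)C(C)C)=C1O | intermediate
17 | (S)-3,5-dihydroxy-4-methyl-4-(3-methylbut-2-en-1-yl)-2-(2-methylpropanoyl)-6-{[2,4,6-trihydroxy-3-(2-methylpropanoyl)phenyl]methyl}cyclohexa-2,5-dien-1-one (chromene-free dimer) | CC(C)=CC[C@@]1(C)C(O)=C(Cc2c(O)cc(O)c(C(=O)C(C)C)c2O)C(=O)C(C(=O)C(C)C)=C1O | intermediate
18 | 3-methylbut-2-enal | CC(C)=CC=O | starting material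
19 | (S)-6-{[5,7-dihydroxy-2,2-dimethyl-8-(2-methylpropanoyl)-2H-chromen-6-yl]methyl}-3,5-dihydroxy-4-methyl-4-(3-methylbut-2-en-1-yl)-2-(2-methylpropanoyl)cyclohexa-2,5-dien-1-one (CNP0301804.1) | CC(C)=CC[C@@]1(C)C(O)=C(Cc2c(O)c3c(c(C(=O)C(C)C)c2O)OC(C)(C)C=C3)C(=O)C(C(=O)C(C)C)=C1O | target

**Step count**

Total: 10 steps. Longest linear sequence: 9 steps (steps 1 to 6, then 8, 9 and 10); step 7 is the one-step side branch.

**Steps most likely to fail**

Step 9. Three processes may spoil it: slow methanolysis of the 4-oxidopyrone, aldol instead of Claisen folding of the opened chain, and base-induced retro-Michael/Michael exchange at the methylene bridge, which would scramble the two halves into homo-coupled material. The fallback sets out from 10 and comes back at 17, with ring B brought in already aromatic. Friedel–Crafts acylation of phloroglucinol with isobutyryl chloride (AlCl3, nitrobenzene/CH2Cl2) should give 2-methyl-1-(2,4,6-trihydroxyphenyl)propan-1-one F1. Monomer 10 is converted into Mannich base 14 as in step 8, and 14 is heated with an excess of F1 (MeCN, 60 °C). Michael addition of one of the two equivalent free ring carbons of F1 to the ring A methide should give 17; the excess of F1 limits double bridging.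

Step 10. The oxatriene may close on the hydroxyl beside the bridge instead of the one beside the ketone, and the warm amine salt may start bridge exchange. The fallback sets out from 10 and comes back at 19, with the pyran ring closed before bridging. The phloroglucinol ketone F1 of the first fallback is condensed with 18 (ethylenediammonium diacetate, toluene, 80 °C) to 1-(5,7-dihydroxy-2,2-dimethyl-2H-chromen-8-yl)-2-methylpropan-1-one F2, and any isomer from closure on the other hydroxyl is removed at this small, cheap stage. Mannich base 14, made from 10 as in step 8, is then heated with F2 (MeCN, 60 °C). F2 has a single free aromatic carbon, flanked by both hydroxyls, so the bridge can form only at the right place, and 19 should result.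

Step 8. The Mannich base may revert, freeing ring A, which then adds to its own methide (homo-coupling), and the pyrone may react through its side-chain methylene instead of C-3. The fallback sets out from 10 and comes back at 15, using a methide precursor that cannot revert. Three-component condensation of 10 with paraformaldehyde and thiophenol (Et3N cat., EtOH, rt) should give (R)-3,5-dihydroxy-4-methyl-4-(3-methylbut-2-en-1-yl)-2-(2-methylpropanoyl)-6-[(phenylsulfanyl)methyl]cyclohexa-2,5-dien-1-one F3, which can be purified. Selective oxidation at sulfur with H2O2 in hexafluoroisopropanol, which leaves the prenyl alkene alone, gives the sulfoxide (R)-3,5-dihydroxy-4-methyl-4-(3-methylbut-2-en-1-yl)-2-(2-methylpropanoyl)-6-[(phenylsulfinyl)methyl]cyclohexa-2,5-dien-1-one F4 (mixture at sulfur). Heating F4 with 13 (toluene, 80 °C) releases the ring A methide by sulfoxide elimination in the absence of any free ring A, and the pyrone should add through C-3 to give 15.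

**Further compounds**

F1 | step 9 | 2-methyl-1-(2,4,6-trihydroxyphenyl)propan-1-one | CC(C)C(=O)c1c(O)cc(O)cc1O
F2 | step 10 | 1-(5,7-dihydroxy-2,2-dimethyl-2H-chromen-8-yl)-2-methylpropan-1-one | CC(C)C(=O)c1c(O)cc(O)c2C=CC(C)(C)Oc12
F3 | step 8 | (R)-3,5-dihydroxy-4-methyl-4-(3-methylbut-2-en-1-yl)-2-(2-methylpropanoyl)-6-[(phenylsulfanyl)methyl]cyclohexa-2,5-dien-1-one | CC(C)=CC[C@@]1(C)C(O)=C(CSc2ccccc2)C(=O)C(C(=O)C(C)C)=C1O
F4 | step 8 | (R)-3,5-dihydroxy-4-methyl-4-(3-methylbut-2-en-1-yl)-2-(2-methylpropanoyl)-6-[(phenylsulfinyl)methyl]cyclohexa-2,5-dien-1-one | CC(C)=CC[C@@]1(C)C(O)=C(CS(=O)c2ccccc2)C(=O)C(C(=O)C(C)C)=C1O
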